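If we repeat these flasks, the thing to watch is how many places on the starting material stay empty once the partner has been taken up.

| setting | Friday's | red | green | blue |
|---|---|---|---|---|
| starting material | 2 mM | 2.0 mM | 2.0 mM | 2.0 mM |
| partner | 4.6 mM (fed, over 30 s) | 3.00 mM (fed, over 30 s) | 4.00 mM (fed, over 30 s) | 6.00 mM (fed, over 30 s) |
| remark | run made earlier |  |  |  |
| time |  | 5.0 min | 5.0 min | 5.0 min |

Friday's run (percent of the starting material charged)

| time / min | bis adduct / % | triple product / % | starting material / % |
|---|---|---|---|
| 0.333 | 33 | 8 | 31 |
| 0.833 | 18 | 18 | 5 |
| 1.50 | 16 | 5 | 8 |
| 2.50 | 17 | 2 | 7 |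
| 4.00 | 15 | 4 | 8 |

(scatter of a reading: 1.5 percentage points)

- steps that have been proposed: starting material + partner -> mono adduct; partner + mono adduct -> bis adduct; partner + bis adduct -> triple product; triple product <-> isomer of the product; starting material <-> dormant form

* how much bis adduct is there at the end, in percent of the starting material charged: for each flask in turn (red, green, blue)

1. Each adduct step adds one partner, so a starting material that reaches the triple product, or its isomer, has taken 3 partners. Mono adduct lacks 2, bis adduct lacks 1, and starting material and its dormant form lack 3.

2. Take the green flask: 4.00 mM of partner on 2.0 mM of starting material is 2.00 partners per starting material. Once they are taken up, 1.00 places per starting material stay empty. These empty places, 3 less the partners charged per starting material, are our count of turnovers still undone. While the count stands above zero, the partner is the limiting reagent.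

3. The same subtraction gives 0.700 for Friday's run, 1.50 for red and 0 for blue.

4. Friday's bis adduct reads 16 %, 17 % and 15 % from 1.50 min on, flat within the scatter of 1.5 percentage points. The mean reading is 16.0 %, which is 0.229 of bis adduct per empty place.

5. Our own rough step is to hold that share fixed from flask to flask. That gives 34.3 % for red, 22.9 % for green and 0 % for blue.

6. The forecast says 33 %, 25 % and 3 %. It differs from our reckoning most plainly in blue, “leaving a small tail” where ours leaves none.

The flasks give 31.0 %, 24.4 % and 1.04 %, and the forecast stands within its margin. In green the partner is at 0 % of its charge at 5.00 min, and a reading ten times later changes nothing.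

    starting material + partner → mono adduct (k = 100 M⁻¹ s⁻¹)
    partner + mono adduct → bis adduct (k = 460 M⁻¹ s⁻¹)
    partner + bis adduct → triple product (k = 91.0 M⁻¹ s⁻¹)
    triple product ⇌ isomer of the product (K = 21.0, k = 0.0530 s⁻¹)
    starting material ⇌ dormant form (K = 0.800, k = 0.0140 s⁻¹)

Green's 1.00 empty places are found again as 1.00, counting starting material, dormant form, mono adduct and bis adduct. In red, with 1.50 empty places, the same count comes to 1.50, of which bis adduct holds 31.0.

The earlier runs and the new flask are calculated on assumed constants.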